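**Retrosynthetic overview**
- Feature: the quinone ring is C1(=O)–C2(OMe)=C3H–C4(=O) and the benzo ring is C4a, C5(H), C6(CH2Ar), C7(CH3), C8(Ar), C8a. The run C4a–C5–C6–C7 carries the substituent pattern of a 2-alkyl-4-benzyl-5-methylfuran. C8 and C8a are the β- and α-carbons of an aryl enone whose carbonyl carbon is C1.
- Endgame: larreantin ⇒ its bis(benzyl ether) quinone ⇒ the 2-methoxy-1-naphthol ⇒ the 2-methoxy-1-tetralone. The forward operations are enolate dehydrogenation without a quinone oxidant, C4 oxygenation with K2NO(SO3)2, and hydrogenolysis followed by air.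
- Key disconnection: tetralone ⇒ furan–enone, by intramolecular furan Diels–Alder reaction and loss of the oxygen bridge as water (bonds C4a–C8a and C7–C8). The benzo ring and the future quinone ring form together in this step, and the purchased furan ring is consumed.
- Furan–enone ⇒ O-benzylvanillin + α-methoxy methyl ketone (Claisen–Schmidt). The ketone ⇒ 3-furylpropanal + 1-ethoxyvinyllithium. The propanal ⇒ 3-benzyl-2-methylfuran + acrolein, an acid-catalysed C5 alkylation that keeps strong base away from the diarylmethane CH2.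
- 3-Benzyl-2-methylfuran ⇒ ethyl 2-methylfuran-3-carboxylate + O-benzyl-4-bromoguaiacol (Weinreb ketone synthesis, mixed-hydride deoxygenation).

Key step: step 10

Notation: Ar = 4-(benzyloxy)-3-methoxyphenyl; bicyclic compounds carry the naphthalene numbering of the target.
Assumption: the methoxy-bearing carbon (future C2) is carried as a racemate with the (S)-enantiomer drawn; this is harmless because the centre is erased when the second ring is aromatised and the target has no stereocentre.

**Step 1**
Reactants: 1 4-bromo-2-methoxyphenol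
Product: 2 1-(benzyloxy)-4-bromo-2-methoxybenzene
Conditions: BnBr (1.1 equiv), K2CO3, DMF, 23 °C
Reagents that add atoms: benzyl bromide, BrCc1ccccc1
Why: Williamson ether synthesis, in which the phenoxide formed by K2CO3 displaces bromide from the benzylic halide while the aryl bromide stays inert.

**Step 2**
Reactants: 3 ethyl 2-methylfuran-3-carboxylate
Product: 4 N-methoxy-N,2-dimethylfuran-3-carboxamide
Conditions: MeNH(OMe)·HCl (1.5 equiv), i-PrMgCl (3 equiv), THF, −20 → 0 °C
Reagents that add atoms: N,O-dimethylhydroxylamine hydrochloride, CNOC.Cl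
Why: Weinreb amide formation by aminolysis of the ester with the chloromagnesium amide made in the flask, a nucleophile too weakly basic at this temperature to deprotonate the furan 2-methyl group.

**Step 3**
Reactants: 2 1-(benzyloxy)-4-bromo-2-methoxybenzene; 4 N-methoxy-N,2-dimethylfuran-3-carboxamide
Product: 6 (4-benzyloxy-3-methoxyphenyl)(2-methylfuran-3-yl)methanone, via arylmagnesium bromide 5 (not isolated)
Conditions: 2, Mg, I2 (cat.), THF, 50 °C; then 4, 0 → 23 °C; 1 M HCl
Reagents that add atoms: none
Why: Weinreb ketone synthesis, in which the magnesium chelate of the tetrahedral adduct survives until the quench so that only one aryl group adds, and the Grignard reagent is preferred to the aryllithium to limit deprotonation of the vinylogously acidic 2-methyl group.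

**Step 4**
Reactants: 6 (4-benzyloxy-3-methoxyphenyl)(2-methylfuran-3-yl)methanone
Product: 7 3-[(4-benzyloxy-3-methoxyphenyl)methyl]-2-methylfuran
Conditions: LiAlH4, AlCl3, Et2O, 0 → 35 °C
Reagents that add atoms: none
Why: Mixed-hydride deoxygenation of a diaryl ketone, in which the aluminium alkoxide of the doubly activated carbinol (3-furyl and p-alkoxyphenyl) ionises under the chloroalane and the cation is trapped by hydride, under conditions that spare the furan, the benzyl ether and the methyl ether.

**Step 5**
Reactants: 7 3-[(4-benzyloxy-3-methoxyphenyl)methyl]-2-methylfuran; 8 acrolein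
Product: 9 3-{4-[(4-benzyloxy-3-methoxyphenyl)methyl]-5-methylfuran-2-yl}propanal
Conditions: 8 (1.5 equiv), AcOH, hydroquinone (cat.), 23 → 40 °C
Reagents that add atoms: none
Why: Acid-catalysed Friedel–Crafts-type conjugate addition of an α-unsubstituted furan to an enal, selective because C5 is the only free α-position and the most nucleophilic carbon of 7, and chosen because a C5 lithiation would have to compete with deprotonation of the diarylmethane CH2 and of the OCH2Ph group.

**Step 6**
Reactants: 9 3-{4-[(4-benzyloxy-3-methoxyphenyl)methyl]-5-methylfuran-2-yl}propanal; 10 ethyl vinyl ether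
Product: 12 5-{4-[(4-benzyloxy-3-methoxyphenyl)methyl]-5-methylfuran-2-yl}-2-ethoxypent-1-en-3-ol (racemic), via 1-ethoxyvinyllithium 11 (not isolated)
Conditions: 10 (3 equiv), t-BuLi (2 equiv), THF, −78 → 0 °C; then 9, −78 °C; H2O
Reagents that add atoms: none
Why: Addition of an acyl anion equivalent (α-lithiated enol ether) to an aldehyde, faster at −78 °C than enolisation, with the new carbinol centre (future C2) formed without facial bias and therefore racemic.

**Step 7**
Reactants: 12 5-{4-[(4-benzyloxy-3-methoxyphenyl)methyl]-5-methylfuran-2-yl}-2-ethoxypent-1-en-3-ol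
Product: 14 5-{4-[(4-benzyloxy-3-methoxyphenyl)methyl]-5-methylfuran-2-yl}-3-methoxypentan-2-one (racemic), via methyl ether 13 (not isolated)
Conditions: NaH, MeI, THF–DMF, 0 → 23 °C; then 1 M HCl, THF, 0 °C
Reagents that add atoms: iodomethane, CI; water, O
Why: Williamson O-methylation of the sodium alkoxide followed by hydrolysis of the very acid-labile enol ether, under acid too mild and brief to open the trialkylfuran and without touching the stereocentre.

**Step 8**
Reactants: 15 vanillin
Product: 16 4-(benzyloxy)-3-methoxybenzaldehyde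
Conditions: BnBr (1.1 equiv), K2CO3, DMF, 23 °C
Reagents that add atoms: benzyl bromide, BrCc1ccccc1
Why: Williamson ether synthesis of the acidic p-formylphenol, with the aldehyde inert to carbonate.

**Step 9**
Reactants: 14 5-{4-[(4-benzyloxy-3-methoxyphenyl)methyl]-5-methylfuran-2-yl}-3-methoxypentan-2-one; 16 4-(benzyloxy)-3-methoxybenzaldehyde
Product: 17 (E)-1-Ar-6-[4-(ArCH2)-5-methylfuran-2-yl]-4-methoxyhex-1-en-3-one (racemic)
Conditions: 16 (1.2 equiv), LiOH·H2O (0.5 equiv), MeOH–THF–H2O, 23 → 50 °C
Reagents that add atoms: none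
Why: Claisen–Schmidt condensation, in which only the aldol at the methyl group can dehydrate (E1cB) while the aldol at the methoxy-bearing carbon is a reversible dead end, and the conjugated (E)-enone is the thermodynamic product.

**Step 10**
Reactants: 17 (E)-1-Ar-6-[4-(ArCH2)-5-methylfuran-2-yl]-4-methoxyhex-1-en-3-one
Product: 19 8-Ar-6-(ArCH2)-2-methoxy-7-methyl-3,4-dihydronaphthalen-1(2H)-one (racemic), via oxanorbornene cycloadduct 18 (not isolated)
Conditions: MeAlCl2 (2.2 equiv), CH2Cl2 (0.01 M), −78 → 23 °C; aq. potassium sodium tartrate; then TsOH·H2O (0.2 equiv), PhMe, 60 °C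
Reagents that add atoms: none
Why: Proposed new method: MeAlCl2 in excess should bind the C1 carbonyl and the C2 methoxy oxygen as a five-membered chelate, lowering the enone LUMO so that the furan (4π, through its 2,5-positions) adds suprafacially to the (E)-alkene (2π) in an asynchronous [4+2] step in which the methyl-bearing furan carbon attacks the aryl-bearing β-carbon (C7–C8) and the chain-bearing furan carbon bonds to the α-carbon (C4a–C8a) to give 18. The Lewis acid then ionises the tertiary, allylic C7–O bond, H8 is lost, and the remaining C4a–OH, which is β to the C1 ketone, leaves with H8a as water (completed by TsOH), so that the benzene ring forms irreversibly and drains an equilibrium expected to favour 17. The closest known reaction type is the MeAlCl2-promoted intramolecular Diels–Alder reaction of furans with enones held by a four-atom keto tether, followed by acid aromatisation of the oxanorbornene, which has not been shown for a 2,4,5-trisubstituted furan paired with an electron-rich β-aryl enone. Both rings close in the one cycloaddition: the future benzo ring (C4a–C5–C6–C7–C8–C8a) as the six-membered carbocycle of the 7-oxanorbornene, and the future quinone ring (C1–C2–C3–C4–C4a–C8a) as a six-membered ring through the tether C4–C3–C2–C1, which should sit exo. The four centres created in 18 (C4a, C7, C8, C8a) follow from suprafacial addition to the (E)-alkene and the exo tether, both epimers at C2 are expected, and all four are erased on aromatisation, so that 19 keeps only the racemic C2 centre and no new stereocentre needs control. The step needs regioselectivity, which the tether secures because only the enone α-carbon can reach the chain-bearing furan carbon, and chemoselectivity for cycloaddition over furan oligomerisation and benzyl ether cleavage, which high dilution, a low starting temperature and preferential chelation of aluminium by the α-methoxy ketone should secure.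

**Step 11**
Reactants: 19 8-Ar-6-(ArCH2)-2-methoxy-7-methyl-3,4-dihydronaphthalen-1(2H)-one
Product: 22 8-Ar-6-(ArCH2)-2-methoxy-7-methylnaphthalen-1-ol, via lithium enolate 20 (not isolated), via 2-methoxynaphthalen-1(4H)-one tautomer 21 (not isolated)
Conditions: LiN(i-Pr)2 (1.1 equiv), THF, −78 °C; PhS(Cl)=Nt-Bu (1.2 equiv), −78 °C; aq. NH4Cl
Reagents that add atoms: none
Why: Mukaiyama dehydrogenation, in which C2 is the only enolisable position, the enolate attacks sulfur and syn-elimination across C2–C3 gives dienone 21 that tautomerises to the naphthol and erases the C2 stereocentre, whereas a high-potential quinone oxidant is avoided because it would abstract hydride from the electron-rich diarylmethane CH2 and overoxidise 22.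

**Step 12**
Reactants: 22 8-Ar-6-(ArCH2)-2-methoxy-7-methylnaphthalen-1-ol
Product: 23 8-Ar-6-(ArCH2)-2-methoxy-7-methylnaphthalene-1,4-dione
Conditions: K2NO(SO3)2 (2.5 equiv), KH2PO4 buffer, acetone–H2O, 23 °C
Reagents that add atoms: potassium nitrosodisulfonate K2NO(SO3)2, [K+].[K+].[O]N(S(=O)(=O)[O-])S(=O)(=O)[O-]
Why: Teuber oxidation, in which one nitrosodisulfonate radical abstracts the phenolic hydrogen and a second couples at the free para position C4 and collapses to the 1,4-quinone, while the fully etherified guaiacyl rings and the diarylmethane are inert to this mild one-electron oxidant.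

**Step 13**
Reactants: 23 8-Ar-6-(ArCH2)-2-methoxy-7-methylnaphthalene-1,4-dione
Product: 25 larreantin, via naphthalene-1,4-diol 24 (not isolated)
Conditions: H2 (1 atm), Pd/C, EtOAc–MeOH, 23 °C; filter; stir under air
Reagents that add atoms: none
Why: Hydrogenolysis of both aryl benzyl ethers with concurrent reduction of the quinone to the hydroquinone, which is the most easily autoxidised phenol present and is returned to the quinone by air while the two guaiacol units remain untouched.

**Compound list**
1 | 4-bromo-2-methoxyphenol | COc1cc(Br)ccc1O | starting material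
2 | 1-(benzyloxy)-4-bromo-2-methoxybenzene | COc1cc(Br)ccc1OCc1ccccc1 | intermediate
3 | ethyl 2-methylfuran-3-carboxylate | CCOC(=O)c1ccoc1C | starting material
4 | N-methoxy-N,2-dimethylfuran-3-carboxamide | CON(C)C(=O)c1ccoc1C | intermediate
5 | [4-(benzyloxy)-3-methoxyphenyl]magnesium bromide (not isolated) | COc1cc([Mg]Br)ccc1OCc1ccccc1 | intermediate
6 | (4-benzyloxy-3-methoxyphenyl)(2-methylfuran-3-yl)methanone | Cc1occc1C(=O)c1ccc(OCc2ccccc2)c(OC)c1 | intermediate
7 | 3-[(4-benzyloxy-3-methoxyphenyl)methyl]-2-methylfuran | Cc1occc1Cc1ccc(OCc2ccccc2)c(OC)c1 | intermediate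
8 | acrolein (prop-2-enal) | C=CC=O | starting material
9 | 3-{4-[(4-benzyloxy-3-methoxyphenyl)methyl]-5-methylfuran-2-yl}propanal | Cc1oc(CCC=O)cc1Cc1ccc(OCc2ccccc2)c(OC)c1 | intermediate
10 | ethyl vinyl ether | C=COCC | starting material
11 | 1-ethoxyvinyllithium (not isolated) | [Li]C(=C)OCC | intermediate
12 | 5-{4-[(4-benzyloxy-3-methoxyphenyl)methyl]-5-methylfuran-2-yl}-2-ethoxypent-1-en-3-ol (racemic, S drawn) | Cc1oc(CC[C@H](O)C(=C)OCC)cc1Cc1ccc(OCc2ccccc2)c(OC)c1 | intermediate
13 | 3-[(4-benzyloxy-3-methoxyphenyl)methyl]-5-(4-ethoxy-3-methoxypent-4-en-1-yl)-2-methylfuran (racemic, S drawn; not isolated) | Cc1oc(CC[C@H](OC)C(=C)OCC)cc1Cc1ccc(OCc2ccccc2)c(OC)c1 | intermediate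
14 | 5-{4-[(4-benzyloxy-3-methoxyphenyl)methyl]-5-methylfuran-2-yl}-3-methoxypentan-2-one (racemic, S drawn) | Cc1oc(CC[C@H](OC)C(C)=O)cc1Cc1ccc(OCc2ccccc2)c(OC)c1 | intermediate
15 | vanillin | COc1cc(C=O)ccc1O | starting material
16 | 4-(benzyloxy)-3-methoxybenzaldehyde | COc1cc(C=O)ccc1OCc1ccccc1 | intermediate
17 | (E)-1-(4-benzyloxy-3-methoxyphenyl)-6-{4-[(4-benzyloxy-3-methoxyphenyl)methyl]-5-methylfuran-2-yl}-4-methoxyhex-1-en-3-one (racemic, S drawn) | Cc1oc(CC[C@H](OC)C(=O)/C=C/c2ccc(OCc3ccccc3)c(OC)c2)cc1Cc1ccc(OCc2ccccc2)c(OC)c1 | intermediate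
18 | 4a,7-epoxy-8-Ar-6-(ArCH2)-2-methoxy-7-methyl-3,4,4a,7,8,8a-hexahydronaphthalen-1(2H)-one (racemic; tether exo, C8 aryl endo; one C2 epimer drawn; not isolated) | CO[C@H]1CC[C@@]23C=C(Cc4ccc(OCc5ccccc5)c(OC)c4)[C@@](C)(O2)[C@H](c2ccc(OCc4ccccc4)c(OC)c2)[C@H]3C1=O | intermediate
19 | 8-(4-benzyloxy-3-methoxyphenyl)-6-[(4-benzyloxy-3-methoxyphenyl)methyl]-2-methoxy-7-methyl-3,4-dihydronaphthalen-1(2H)-one (racemic, S drawn) | CO[C@H]1CCc2cc(Cc3ccc(OCc4ccccc4)c(OC)c3)c(C)c(-c3ccc(OCc4ccccc4)c(OC)c3)c2C1=O | intermediate
20 | lithium enolate of 19 (not isolated) | [Li]OC1=C(OC)CCc2cc(Cc3ccc(OCc4ccccc4)c(OC)c3)c(C)c(-c3ccc(OCc4ccccc4)c(OC)c3)c21 | intermediate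
21 | 8-Ar-6-(ArCH2)-2-methoxy-7-methylnaphthalen-1(4H)-one (not isolated) | COC1=CCc2cc(Cc3ccc(OCc4ccccc4)c(OC)c3)c(C)c(-c3ccc(OCc4ccccc4)c(OC)c3)c2C1=O | intermediate
22 | 8-Ar-6-(ArCH2)-2-methoxy-7-methylnaphthalen-1-ol | COc1ccc2cc(Cc3ccc(OCc4ccccc4)c(OC)c3)c(C)c(-c3ccc(OCc4ccccc4)c(OC)c3)c2c1O | intermediate
23 | 8-Ar-6-(ArCH2)-2-methoxy-7-methylnaphthalene-1,4-dione (larreantin bis(benzyl ether)) | COC1=CC(=O)c2cc(Cc3ccc(OCc4ccccc4)c(OC)c3)c(C)c(-c3ccc(OCc4ccccc4)c(OC)c3)c2C1=O | intermediate
24 | 8-(4-hydroxy-3-methoxyphenyl)-6-[(4-hydroxy-3-methoxyphenyl)methyl]-2-methoxy-7-methylnaphthalene-1,4-diol (not isolated) | COc1cc(O)c2cc(Cc3ccc(O)c(OC)c3)c(C)c(-c3ccc(O)c(OC)c3)c2c1O | intermediate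
25 | larreantin | COC1=CC(=O)c2cc(Cc3ccc(O)c(OC)c3)c(C)c(-c3ccc(O)c(OC)c3)c2C1=O | target

**Step count**
Total step count: 13. Longest linear sequence: 11 steps (from 3 through steps 2, 3, 4, 5, 6, 7, 9, 10, 11, 12, 13; the branch from 1 has the same length).

**Steps most likely to fail**

**1. Step 10.**
- What may go wrong: the cycloaddition equilibrium may lie so far on the open side that bridge opening never competes. Loss of cinnamoyl conjugation and formation of a quaternary carbon next to a benzylic carbon both work against the adduct. Lewis-acid-induced furan oligomerisation or loss of the benzyl ethers may then take over.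
- Fallback: known chemistry only; it sets out from 2 and comes back at 23.
- Sonogashira coupling of 2 with propyne (PdCl2(PPh3)2, CuI, Et3N, DMF) should give 1-(benzyloxy)-2-methoxy-4-(prop-1-yn-1-yl)benzene F1.
- Syn-protoboration (CuCl, Xantphos, NaOt-Bu, B2pin2, MeOH) places boron on the methyl-bearing carbon and gives the (Z)-alkenyl pinacol boronate F2.
- In parallel, Grignard reagent 5 made from 2 is allylated with 2,3-dibromopropene to give 1-(benzyloxy)-4-(2-bromoprop-2-en-1-yl)-2-methoxybenzene F3.
- Suzuki–Miyaura coupling of the two (PdCl2(dppf), K3PO4, THF–H2O) proceeds with retention and gives (E)-1-Ar-3-(ArCH2)-2-methylbuta-1,3-diene F4.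
- Heating this diene with 2-methoxy-1,4-benzoquinone in toluene should give the cis-fused endo tetrahydronaphthoquinone adduct F5 at the unsubstituted quinone double bond.
- The aryl-bearing diene terminus should end next to the carbonyl adjacent to the methoxy carbon, because the other carbonyl is deactivated as a vinylogous ester.
- Enolisation with Et3N and oxidation with MnO2 in CH2Cl2 then aromatises the new ring to 23.

**2. Step 11.**
- What may go wrong: sulfur transfer to the fully substituted, peri-hindered enolate carbon may be slow. The electron-rich naphthol may also be oxidised further during the reaction or work-up.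
- Fallback: it sets out from 19 and comes back at 22, moving the C–H removal to β-hydride elimination from a palladium enolate.
- TMSOTf and Et3N (CH2Cl2, 0 °C) convert 19 into the isolated trimethylsilyl enol ether F6.
- Pd(OAc)2 (1 equiv) in MeCN then effects a Saegusa–Ito oxidation across C2–C3 to 21, which tautomerises to 22.

**3. Step 5.**
- What may go wrong: polymerisation of acrolein, and acid-induced condensation of the product aldehyde with a second furan, may consume the material.
- Fallback: it sets out from 7 and comes back at 9.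
- Bromination with N-bromosuccinimide (THF, −20 °C, dark) at the free α-position gives 3-(ArCH2)-5-bromo-2-methylfuran F7.
- This bromide is used at once in a Heck reaction with allyl alcohol (Pd(OAc)2, Bu4NCl, NaHCO3, DMF, 50 °C). β-Hydride elimination toward the carbinol carbon and tautomerisation of the enol deliver 9.

**Further compounds**
F1 | step 10 | 1-(benzyloxy)-2-methoxy-4-(prop-1-yn-1-yl)benzene | CC#Cc1ccc(OCc2ccccc2)c(OC)c1
F2 | step 10 | (Z)-2-[1-(4-benzyloxy-3-methoxyphenyl)prop-1-en-2-yl]-4,4,5,5-tetramethyl-1,3,2-dioxaborolane | C/C(B1OC(C)(C)C(C)(C)O1)=C\c1ccc(OCc2ccccc2)c(OC)c1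
F3 | step 10 | 1-(benzyloxy)-4-(2-bromoprop-2-en-1-yl)-2-methoxybenzene | C=C(Br)Cc1ccc(OCc2ccccc2)c(OC)c1
F4 | step 10 | (E)-1-(4-benzyloxy-3-methoxyphenyl)-3-[(4-benzyloxy-3-methoxyphenyl)methyl]-2-methylbuta-1,3-diene | C=C(Cc1ccc(OCc2ccccc2)c(OC)c1)/C(C)=C/c1ccc(OCc2ccccc2)c(OC)c1
F5 | step 10 | 8-Ar-6-(ArCH2)-2-methoxy-7-methyl-4a,5,8,8a-tetrahydronaphthalene-1,4-dione (racemic; H4a, H8 and H8a on one face) | COC1=CC(=O)[C@H]2CC(Cc3ccc(OCc4ccccc4)c(OC)c3)=C(C)[C@@H](c3ccc(OCc4ccccc4)c(OC)c3)[C@H]2C1=O
F6 | step 11 | {[8-Ar-6-(ArCH2)-2-methoxy-7-methyl-3,4-dihydronaphthalen-1-yl]oxy}trimethylsilane | C[Si](C)(C)OC1=C(OC)CCc2cc(Cc3ccc(OCc4ccccc4)c(OC)c3)c(C)c(-c3ccc(OCc4ccccc4)c(OC)c3)c21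
F7 | step 5 | 3-[(4-benzyloxy-3-methoxyphenyl)methyl]-5-bromo-2-methylfuran | Cc1oc(Br)cc1Cc1ccc(OCc2ccccc2)c(OC)c1
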